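The chair opened the meeting on the flask with 18 µM of enzyme and tabled the recipes, the earlier runs and the questions.

| setting | green | teal | flask |
|---|---|---|---|
| starting material | 0.10 M | 0.10 M | 0.10 M |
| protic impurity | 2 mM | 2 mM | 2.00 mM |
| enzyme | 9 µM | 14 µM | 18 µM |
| remark | run made earlier | run made earlier |  |
| time |  |  | 50 min |

| run | time / min | starting material / % | product / % |
|---|---|---|---|
| green | 2.50 | 22.3 | 75.3 |
| green | 8.00 | 0 | 97.2 |
| green | 15.0 | 0 | 99.6 |
| green | 20.0 | 0.2 | 97.7 |
| green | 30.0 | 0.3 | 97.8 |
| green | 40.0 | 0 | 98.8 |
| green | 50.0 | 0 | 97.2 |
| teal | 4.00 | 0.9 | 96.6 |
| teal | 6.00 | 0.2 | 98.0 |
| teal | 10.0 | 0.5 | 100.3 |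
| teal | 15.0 | 0.8 | 97.8 |
| teal | 20.0 | 0 | 99.1 |
| teal | 30.0 | 0.2 | 98.0 |
| teal | 50.0 | 0 | 97.6 |

(each reading ± 1 percentage point)

- which holds at 50 min: what has brought the reaction to rest, or that it has not come to rest (all of the starting material has reacted / no working catalyst is left / forward and back rates have come level / it is still moving)
- part of the starting material gone at 50 min
- the product standing at 50 min, as a percentage of the starting material charged

- steps under discussion: enzyme -> spent catalyst; starting material + enzyme -> product + enzyme; starting material + protic impurity -> quenched substrate
- the reaction counts as stopped when no species that holds the starting material changes by six tenths of a point or more over the second half of the time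

The analyst reported starting material at 0% in the green run at 8.00 min and 0.9% in the teal run at 4.00 min, within the scatter of zero, so neither run showed a stalled residue. The kineticist proposed the impurity toll, c(protic impurity)/c(starting material), the share of the charge lost to the quench if the impurity is its limiting reagent, 2.00%. As a first answer, she said, the product stands at 98.0%, and the late readings average 98.0% in the green run and 98.2% in the teal run.

The process chemist put that answer back: might the flask, with more enzyme than the teal run, finish before the toll is paid? The readings of the green run already fell 2.4 percentage points short of the charge at 2.50 min, close to the toll, with 22.3% of starting material still standing. Scaled by the enzyme charges, the time of that reading becomes 1.25 min for the flask, earlier than the first reading of either run, so the runs do not test it. But the late average of the teal run stands 0.20 points above that of the green run, less than the scatter of a reading. The second round therefore returned the same 98.0%, which these minutes adopt as their own reckoning.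

The forecast read all of the starting material has reacted, conversion 100%, and product 98.1% (97.6% to 98.8%), holding that “quenching is fast and barely depends on enzyme level”.

The flask gives all of the starting material has reacted, conversion 100%, and product 98.0%.

    enzyme → spent catalyst (k = 5.20 × 10⁻⁵ s⁻¹)
    starting material + enzyme → product + enzyme, rate k2*[starting material]*[enzyme]/(1 + ([starting material]/Km2) + ([starting material]/Ksi2)^2) (0.0730 M, 0.0650 M, k = 2600 L mol⁻¹ s⁻¹)
    starting material + protic impurity → quenched substrate (k = 11.0 L mol⁻¹ s⁻¹)

In this flask quenched substrate stands at 2.00% at 50.0 min, level with the toll, and protic impurity at 0%; at the start the enzyme step used starting material at 0.45 of the quench rate. The neighbouring flask is this one with 8.00 mM of protic impurity, so its toll is 8.00% and its reckoned product 92.0%. In that neighbouring flask, at 50.0 min, protic impurity stands at 0%, quenched substrate at 8.00%, and product at 92.0%.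

Readings and results are calculated on assumed constants; noise was put on by code.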